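**Plan**

- Retrosynthesis: remove the C7 silyl ether and the C4 1,3-dithiane, cut the aryl ether bond O1–C8a of ring C, cut C3–C4 between a ring-A dithiane anion and a ring-B oxirane, and cut the geranyl ether bond at O4'.
- Forward: ring A is carried as a silylated 2-bromoaryl dithiane and ring B as a geranylated (R)-aryloxirane. The two are joined at C3–C4, ring C is then closed by copper-catalysed O-arylation, and the ketone and phenol are unmasked last.
- Enabling feature: O1–C8a is an aryl–oxygen bond on ring A next to C4a, so the C2 hydroxyl can be arylated at the brominated C8a without breaking any bond to C2. Holding C4 as a dithiane removes the β-hydroxy ketone and with it dehydration and retro-aldol cleavage under base.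
- Stereochemistry: C2, the only stereocentre, is set by asymmetric transfer hydrogenation of the α-chloro ketone. The (R)-chlorohydrin gives the (R)-oxirane and then the (S)-carbinol (a change of descriptor only), which is carried unchanged into the (S)-flavanone.

Key step: step 7

Remark: commercial geraniol is taken as the pure (2E) isomer; "geranyl" below means (2E)-3,7-dimethylocta-2,6-dien-1-yl.

**Route**

Step 1
Reactants: 1 2-bromo-4-hydroxybenzaldehyde
Product: 2 2-bromo-4-(triisopropylsilyloxy)benzaldehyde
Conditions: TIPSCl, imidazole, DMF, 0 °C → rt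
Reagents that add atoms: triisopropylsilyl chloride (TIPSCl), SMILES CC(C)[Si](Cl)(C(C)C)C(C)C
Why: Imidazole-mediated silylation of a phenol (silyl ether formation) removes the acidic O–H before the organolithium chemistry, and the bulky triisopropylsilyl group should survive the Lewis acid of step 2, the amide base of step 6 and the hot carbonate of step 7.

Step 2
Reactants: 2 2-bromo-4-(triisopropylsilyloxy)benzaldehyde; 3 propane-1,3-dithiol
Product: 4 2-[2-bromo-4-(triisopropylsilyloxy)phenyl]-1,3-dithiane
Conditions: BF3·OEt2 (0.3 equiv), CH2Cl2, 0 °C → rt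
Reagents that add atoms: none
Why: Lewis acid-catalysed dithioacetalisation of an aryl aldehyde is routine and turns the future C4 into a Corey–Seebach acyl anion equivalent, while the aryl bromide and aryl silyl ether are inert to BF3·OEt2 at this temperature.

Step 3
Reactants: 5 2-chloro-1-(4-hydroxyphenyl)ethanone; 6 geraniol
Product: 7 2-chloro-1-[4-(geranyloxy)phenyl]ethanone
Conditions: PPh3, DIAD, THF, 0 °C (betaine pre-formed), then 6, then 5, 0 °C → rt
Reagents that add atoms: none
Why: Mitsunobu etherification joins the acidic para-acyl phenol to the primary allylic alcohol by SN2 at C1 under neutral conditions, so no free phenoxide can attack the phenacyl chloride, pre-forming the betaine keeps PPh3 away from the C–Cl bond, and the (E)-alkene is untouched.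

Step 4
Reactants: 7 2-chloro-1-[4-(geranyloxy)phenyl]ethanone
Product: 8 (R)-2-chloro-1-[4-(geranyloxy)phenyl]ethanol
Conditions: RuCl[(S,S)-TsDPEN](p-cymene) (1 mol%), HCO2H/Et3N (5:2), EtOAc, rt
Reagents that add atoms: none
Why: Noyori asymmetric transfer hydrogenation of an aryl chloromethyl ketone, in which the (S,S)-ligand should deliver hydride to the same carbonyl face as in acetophenone (aryl to η6-arene contact), which is the (R) descriptor here because CH2Cl outranks aryl; formate does not reduce the trisubstituted alkenes or the C–Cl bond.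

Step 5
Reactants: 8 (R)-2-chloro-1-[4-(geranyloxy)phenyl]ethanol
Product: 9 (R)-2-[4-(geranyloxy)phenyl]oxirane
Conditions: 2 M NaOH (aq), i-PrOH/THF, 0 °C → rt; extractive work-up, no silica gel
Reagents that add atoms: none
Why: Intramolecular Williamson closure (3-exo-tet) of the chlorohydrin alkoxide onto CH2Cl forms the oxirane without touching the carbinol carbon, so the (R) configuration is carried over; the electron-rich oxirane is acid-labile and is therefore used crude.

Step 6
Reactants: 4 2-[2-bromo-4-(triisopropylsilyloxy)phenyl]-1,3-dithiane; 9 (R)-2-[4-(geranyloxy)phenyl]oxirane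
Product: 11 (S)-2-{2-[2-bromo-4-(triisopropylsilyloxy)phenyl]-1,3-dithian-2-yl}-1-[4-(geranyloxy)phenyl]ethanol, via 2-lithio-2-aryl-1,3-dithiane 10 (not isolated)
Conditions: 4 (1.2 equiv), LiN(i-Pr)2 (1.15 equiv), THF, −78 → −20 °C; then 9, DMPU, −20 °C → rt; H2O quench
Reagents that add atoms: none
Why: Corey–Seebach umpolung, in which the amide base removes the acidic dithiane C–H without the bromine–lithium exchange an alkyllithium would cause, and the hindered carbanion opens the monosubstituted oxirane by SN2 at the CH2 terminus, so the C–O bond of the stereocentre is untouched and (R) becomes (S) only because CH2 drops in CIP rank.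

Step 7
Reactants: 11 (S)-2-{2-[2-bromo-4-(triisopropylsilyloxy)phenyl]-1,3-dithian-2-yl}-1-[4-(geranyloxy)phenyl]ethanol
Product: 12 (S)-2-[4-(geranyloxy)phenyl]-7-(triisopropylsilyloxy)spiro[chromane-4,2'-[1,3]dithiane]
Conditions: CuI (20 mol%), 3,4,7,8-tetramethyl-1,10-phenanthroline (40 mol%), Cs2CO3 (2 equiv), toluene, 110 °C, Ar
Reagents that add atoms: none
Why: Cs2CO3 and the CuI–phenanthroline complex should convert the secondary benzylic alcohol into an alkoxide of monovalent copper, which adds oxidatively to the C8a–Br bond to give a trivalent copper aryl alkoxide and forms O1–C8a by C–O reductive elimination. The closest known reaction type is the Ullmann-type intramolecular O-arylation of secondary alcohols with aryl bromides to give chromans. Ring C closes in a 6-exo mode at the sp2 carbon C8a through a seven-membered cuprate, helped by the Thorpe–Ingold effect of the fully substituted dithiane carbon C4. No stereocentre is created, and C2 keeps its (S) configuration because only its O–H bond reacts. The step needs C–O coupling to win over dehydration, retro-aldol cleavage, β-hydride loss and hydrodebromination: the dithiane leaves no carbonyl and hence no enolisable β-hydroxy ketone, the carbonate base in toluene spares the silyl and geranyl ethers, and the chelating ligand at raised loading is meant to offset sulfur coordination to copper.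

Step 8
Reactants: 12 (S)-2-[4-(geranyloxy)phenyl]-7-(triisopropylsilyloxy)spiro[chromane-4,2'-[1,3]dithiane]
Product: 13 (S)-2-[4-(geranyloxy)phenyl]-7-(triisopropylsilyloxy)chroman-4-one
Conditions: MeI (excess), CaCO3, MeCN/H2O (9:1), 45 °C
Reagents that add atoms: water, SMILES O
Why: Alkylative dithiane hydrolysis, in which S-methylation gives a sulfonium salt that ionises to a thionium ion stabilised by the ortho- and para-oxygenated ring A and is trapped by water, while CaCO3 scavenges HI so that the geranyl ether, the silyl ether and C2 see neither acid nor base.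

Step 9
Reactants: 13 (S)-2-[4-(geranyloxy)phenyl]-7-(triisopropylsilyloxy)chroman-4-one
Product: 14 (S)-2-[4-(geranyloxy)phenyl]-7-hydroxychroman-4-one (target)
Conditions: Bu4NF, AcOH (1:1), THF, 0 °C
Reagents that add atoms: none
Why: Fluoride-mediated desilylation of an aryl silyl ether whose phenoxide (para to the carbonyl) is a good leaving group, with acetic acid protonating that phenoxide at once so that the base-induced ring opening to the chalcone, which would racemise C2, is avoided.

**Compound list**

1 | 2-bromo-4-hydroxybenzaldehyde | O=Cc1ccc(O)cc1Br | starting material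
2 | 2-bromo-4-(triisopropylsilyloxy)benzaldehyde | O=Cc1ccc(O[Si](C(C)C)(C(C)C)C(C)C)cc1Br | intermediate
3 | propane-1,3-dithiol | SCCCS | starting material
4 | 2-[2-bromo-4-(triisopropylsilyloxy)phenyl]-1,3-dithiane | Brc1cc(O[Si](C(C)C)(C(C)C)C(C)C)ccc1C1SCCCS1 | intermediate
5 | 2-chloro-1-(4-hydroxyphenyl)ethanone | O=C(CCl)c1ccc(O)cc1 | starting material
6 | geraniol, (2E)-3,7-dimethylocta-2,6-dien-1-ol | CC(C)=CCC/C(C)=C/CO | starting material
7 | 2-chloro-1-[4-(geranyloxy)phenyl]ethanone | CC(C)=CCC/C(C)=C/COc1ccc(C(=O)CCl)cc1 | intermediate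
8 | (R)-2-chloro-1-[4-(geranyloxy)phenyl]ethanol | CC(C)=CCC/C(C)=C/COc1ccc([C@@H](O)CCl)cc1 | intermediate
9 | (R)-2-[4-(geranyloxy)phenyl]oxirane | CC(C)=CCC/C(C)=C/COc1ccc([C@@H]2CO2)cc1 | intermediate
10 | 2-lithio-2-[2-bromo-4-(triisopropylsilyloxy)phenyl]-1,3-dithiane (formed in the flask) | [Li]C1(c2ccc(O[Si](C(C)C)(C(C)C)C(C)C)cc2Br)SCCCS1 | intermediate
11 | (S)-2-{2-[2-bromo-4-(triisopropylsilyloxy)phenyl]-1,3-dithian-2-yl}-1-[4-(geranyloxy)phenyl]ethanol | CC(C)=CCC/C(C)=C/COc1ccc([C@@H](O)CC2(c3ccc(O[Si](C(C)C)(C(C)C)C(C)C)cc3Br)SCCCS2)cc1 | intermediate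
12 | (S)-2-[4-(geranyloxy)phenyl]-7-(triisopropylsilyloxy)spiro[chromane-4,2'-[1,3]dithiane] | CC(C)=CCC/C(C)=C/COc1ccc([C@@H]2CC4(SCCCS4)c3ccc(O[Si](C(C)C)(C(C)C)C(C)C)cc3O2)cc1 | intermediate
13 | (S)-2-[4-(geranyloxy)phenyl]-7-(triisopropylsilyloxy)chroman-4-one | CC(C)=CCC/C(C)=C/COc1ccc([C@@H]2CC(=O)c3ccc(O[Si](C(C)C)(C(C)C)C(C)C)cc3O2)cc1 | intermediate
14 | (S)-2-[4-(geranyloxy)phenyl]-7-hydroxychroman-4-one | CC(C)=CCC/C(C)=C/COc1ccc([C@@H]2CC(=O)c3ccc(O)cc3O2)cc1 | target

**Step count**

Total steps: 9. Longest linear sequence: 7 steps (5 → 7 → 8 → 9 → 11 → 12 → 13 → 14, steps 3 to 9).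

**Steps most likely to fail**

1. Step 6. The hindered aryl dithiane anion may attack the oxirane slowly or at the benzylic carbon, the base may metalate the bromoarene, and the electron-rich oxirane may rearrange before it is consumed. The fallback sets out from aldehyde 2 (with geraniol 6 and dithiol 3) and comes back at 11, building C3–C4 through an ynone and setting C2 afterwards.
   - Colvin homologation of 2 (Me3SiCHN2, LiN(i-Pr)2, THF, −78 °C → rt) would give 2-bromo-1-ethynyl-4-(triisopropylsilyloxy)benzene F1.
   - LiN(i-Pr)2 would convert it into lithium [2-bromo-4-(triisopropylsilyloxy)phenyl]acetylide F2, which should add to 4-(geranyloxy)benzaldehyde F3 (from 6 and 4-hydroxybenzaldehyde under the Mitsunobu conditions of step 3) to give racemic 3-[2-bromo-4-(triisopropylsilyloxy)phenyl]-1-[4-(geranyloxy)phenyl]prop-2-yn-1-ol F4.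
   - MnO2 in CH2Cl2 would oxidise this to 3-[2-bromo-4-(triisopropylsilyloxy)phenyl]-1-[4-(geranyloxy)phenyl]prop-2-yn-1-one F5.
   - Base-mediated double conjugate addition of 3 (NaOMe, MeOH/CH2Cl2, −10 °C → rt) would place the dithiane on the ring-A carbon and give 2-{2-[2-bromo-4-(triisopropylsilyloxy)phenyl]-1,3-dithian-2-yl}-1-[4-(geranyloxy)phenyl]ethanone F6.
   - Asymmetric transfer hydrogenation with RuCl[(S,S)-TsDPEN](p-cymene) and HCO2H/Et3N, which here corresponds to the (S) descriptor because aryl outranks CH2, would return to 11.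

2. Step 7. The two sulfur atoms of the dithiane may sequester copper so that C–O coupling stalls, or the aryl bromide may be reduced instead. The fallback sets out from 11 and comes back at 13, keeping the copper-mediated O1–C8a closure but carrying C4 at the alcohol oxidation level.
   - MeI/CaCO3 hydrolysis of 11 in aqueous MeCN would give (S)-1-[2-bromo-4-(triisopropylsilyloxy)phenyl]-3-[4-(geranyloxy)phenyl]-3-hydroxypropan-1-one F7.
   - This would be reduced at once under Narasaka–Prasad conditions (Et2BOMe, NaBH4, THF/MeOH, −78 °C) to the syn diol (1R,3S)-1-[2-bromo-4-(triisopropylsilyloxy)phenyl]-3-[4-(geranyloxy)phenyl]propane-1,3-diol F8, which has no carbonyl and so cannot dehydrate or undergo retro-aldol cleavage under base.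
   - CuI, 3,4,7,8-tetramethyl-1,10-phenanthroline and Cs2CO3 in toluene should then close ring C through the C2 hydroxyl only, since the C4 hydroxyl could reach C8a only through a four-membered ring, giving (2S,4R)-2-[4-(geranyloxy)phenyl]-7-(triisopropylsilyloxy)chroman-4-ol F9.
   - Benzylic oxidation with MnO2 in CH2Cl2 would return to 13.

3. Step 9. Fluoride or the liberated phenoxide may trigger retro-oxa-Michael opening of ring C to the chalcone and reclosure, eroding the configuration at C2, or the cleavage may be incomplete under buffering. The fallback sets out from 12 and comes back at 14, reversing the order of the two unmaskings.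
   - Bu4NF in THF would desilylate at the dithiane stage, where no carbonyl is present and ring opening is impossible, to give (S)-2-[4-(geranyloxy)phenyl]spiro[chromane-4,2'-[1,3]dithian]-7-ol F10.
   - MeI/CaCO3 in aqueous MeCN would then unveil the ketone and give 14 directly, so that the free flavanone never meets fluoride.

**Further compounds**

F1 | step 6 | 2-bromo-1-ethynyl-4-(triisopropylsilyloxy)benzene | C#Cc1ccc(O[Si](C(C)C)(C(C)C)C(C)C)cc1Br
F2 | step 6 | lithium [2-bromo-4-(triisopropylsilyloxy)phenyl]acetylide | [Li]C#Cc1ccc(O[Si](C(C)C)(C(C)C)C(C)C)cc1Br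
F3 | step 6 | 4-(geranyloxy)benzaldehyde | CC(C)=CCC/C(C)=C/COc1ccc(C=O)cc1
F4 | step 6 | rac-3-[2-bromo-4-(triisopropylsilyloxy)phenyl]-1-[4-(geranyloxy)phenyl]prop-2-yn-1-ol | CC(C)=CCC/C(C)=C/COc1ccc(C(O)C#Cc2ccc(O[Si](C(C)C)(C(C)C)C(C)C)cc2Br)cc1
F5 | step 6 | 3-[2-bromo-4-(triisopropylsilyloxy)phenyl]-1-[4-(geranyloxy)phenyl]prop-2-yn-1-one | CC(C)=CCC/C(C)=C/COc1ccc(C(=O)C#Cc2ccc(O[Si](C(C)C)(C(C)C)C(C)C)cc2Br)cc1
F6 | step 6 | 2-{2-[2-bromo-4-(triisopropylsilyloxy)phenyl]-1,3-dithian-2-yl}-1-[4-(geranyloxy)phenyl]ethanone | CC(C)=CCC/C(C)=C/COc1ccc(C(=O)CC2(c3ccc(O[Si](C(C)C)(C(C)C)C(C)C)cc3Br)SCCCS2)cc1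
F7 | step 7 | (S)-1-[2-bromo-4-(triisopropylsilyloxy)phenyl]-3-[4-(geranyloxy)phenyl]-3-hydroxypropan-1-one | CC(C)=CCC/C(C)=C/COc1ccc([C@@H](O)CC(=O)c2ccc(O[Si](C(C)C)(C(C)C)C(C)C)cc2Br)cc1
F8 | step 7 | (1R,3S)-1-[2-bromo-4-(triisopropylsilyloxy)phenyl]-3-[4-(geranyloxy)phenyl]propane-1,3-diol | CC(C)=CCC/C(C)=C/COc1ccc([C@@H](O)C[C@@H](O)c2ccc(O[Si](C(C)C)(C(C)C)C(C)C)cc2Br)cc1
F9 | step 7 | (2S,4R)-2-[4-(geranyloxy)phenyl]-7-(triisopropylsilyloxy)chroman-4-ol | CC(C)=CCC/C(C)=C/COc1ccc([C@@H]2C[C@@H](O)c3ccc(O[Si](C(C)C)(C(C)C)C(C)C)cc3O2)cc1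
F10 | step 9 | (S)-2-[4-(geranyloxy)phenyl]spiro[chromane-4,2'-[1,3]dithian]-7-ol | CC(C)=CCC/C(C)=C/COc1ccc([C@@H]2CC4(SCCCS4)c3ccc(O)cc3O2)cc1
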